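Set the beta run beside the theta run: beta charges twice the starting material of theta, at the same 0 °C and the same equivalents of reagent, yet it keeps less of its charge as target, a plateau fraction of 0.282 against 0.387. Here are the flasks, the readings and the questions.

| flask | starting material | reagent | capture agent | temperature | remark | time |
|---|---|---|---|---|---|---|
| epsilon | 0.050 M | 2.5 equiv | 5 mM | −15 °C | run made earlier |  |
| beta | 0.050 M | 2.5 equiv | 3.4 mM | 0 °C | run made earlier |  |
| zeta | 0.050 M | 2.5 equiv | 7.5 mM | −15 °C | run made earlier |  |
| theta | 0.025 M | 2.5 equiv | 5 mM | 0 °C | run made earlier |  |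
| violet | 0.050 M | 2.50 equiv (in portions, 5, over 4.0 min) | 5.00 mM | 0 °C | first portion at the start, last at 4.0 min | 6.0 min |
| green | 0.050 M (fed, over 4.0 min) | 2.50 equiv | 5.00 mM | 0 °C | all else is in the flask from the start; the feed brings no volume worth counting | 6.0 min |
| grey | 0.050 M | 2.50 equiv (fed, over 4.0 min) | 5.00 mM | 0 °C | all else is in the flask from the start; the feed brings no volume worth counting | 6.0 min |
| blue | 0.050 M | 2.50 equiv (fed, over 4.0 min) | 5.00 mM |  | the addition at −20 °C, then warmed to 0 °C; the feed brings no volume worth counting | 6.0 min |

| run | time / min | target / % | starting material / % |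
|---|---|---|---|
| epsilon | 1.00 | 54.6 | 4.6 |
| epsilon | 3.00 | 55.4 | 0 |
| epsilon | 6.00 | 55.0 | 0.1 |
| epsilon | 8.00 | 55.1 | 0 |
| epsilon | 12.0 | 55.5 | 0 |
| beta | 0.333 | 27.1 | 20.0 |
| beta | 0.833 | 28.3 | 4.1 |
| beta | 1.50 | 27.7 | 1.2 |
| beta | 2.50 | 27.7 | 0.3 |
| beta | 4.00 | 29.0 | 0 |
| zeta | 0.667 | 51.9 | 10.7 |
| zeta | 2.00 | 55.6 | 0 |
| zeta | 3.00 | 54.8 | 0.1 |
| zeta | 5.00 | 55.0 | 0.1 |
| zeta | 8.00 | 56.1 | 0.9 |
| theta | 0.667 | 37.0 | 13.0 |
| theta | 1.33 | 38.5 | 2.5 |
| theta | 2.00 | 38.8 | 0.7 |
| theta | 3.00 | 38.4 | 1.5 |
| theta | 4.00 | 38.9 | 0 |

(readings scatter by 0.5 percentage points)

- the best flask by amount of target, in percent of the starting material charged; "all alike" if 1.5 percentage points covers them all (violet / green / grey / blue / all alike)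
- amount of target at the end, in percent of the starting material charged, violet
- amount of target at the end, in percent of the starting material charged, green
- amount of target at the end, in percent of the starting material charged, grey
- amount of target at the end, in percent of the starting material charged, blue

- the numbers in the tables scatter by 0.5 percentage points (one standard deviation)

Write each plateau as odds, a selectivity factor: the fraction of the charge that became target over the fraction that did not.

beta: odds = 0.392
theta: odds = 0.630

Then divide the logarithm of their ratio by the logarithm of the charge ratio:

n = 0.683

Call this the charge exponent, the power of the whole charge by which the odds fall at fixed temperature and equivalents, a reading from these two runs. Beta and theta also differ in capture agent, 3.4 mM against 5 mM, so the exponent puts two changes down to one; at −15 °C going from 5 mM to 7.5 mM leaves the plateau readings at 0.553 and 0.554, so take the capture agent as a small correction at 0 °C too, which is an assumption and no finding.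

Next ask whether the odds follow the starting material standing or the material already reacted. In the beta run, the target read was a share of 0.339 of what was consumed up to 0.333 min, but the net gain of target was a smaller share, 0.0755, of what was consumed from there to 0.833 min, while the standing fraction fell from 20.0 % to 4.10 %; that gain is 1.2 percentage points between readings that each scatter by 0.5 points, so the smaller share is a rough reading. A loss needing two starting material at once should ease as they thin, and on these readings this one did not, so as my own working choice apply the exponent to the whole charge.

Green, fed over 4.0 min, receives the same whole charge of starting material as beta, so reckon its odds and target fraction as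

odds = 0.392, target = 0.282

Leave violet, grey and blue unreckoned, since the runs give no odds for reagent fed slowly.

The forecast, reasoning that “the capture agent seems to die during the run”, names blue as best, with violet 38 %, green 13 %, grey 38 % and blue 54 %, and so differs from my reckoning on green.

The flasks give violet 12.8 %, green 27.1 %, grey 13.7 % and blue 42.4 %, and the best is blue.

    reagent + open intermediate → target (k = 6.04 /M/s, Ea = 38.0 kJ/mol)
    2 starting material → self-condensation product (k = 0.518 /M/s, Ea = 52.0 kJ/mol)
    starting material + target → side product (k = 1.70 /M/s, Ea = 39.0 kJ/mol)
    starting material ⇌ open intermediate + leaving ligand, settled at all times (K = 9.76 × 10⁻⁴ M, ΔH = −63.0 kJ/mol)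
    open intermediate + capture agent → trapped intermediate (k = 1.82 /M/s, Ea = 52.0 kJ/mol)
    (constants at 0 °C)

Green ends with odds of 0.372 against the 0.392 reckoned, and at 6.00 min its side product holds 67.1 % of the charge while its self-condensation product holds 4.92 %. Now carry the exponent, read from runs at 0 °C, to blue, which has its addition at −20 °C and whose odds are 0.737. Moved from 0.050 M down to the 0.013 M of its neighbour, which keeps the equivalents, loadings and time of blue, they become 1.85, a target of 64.9 %, and that neighbour holds 64.4 %.

(The data come from a simulation on assumed constants; scatter was added.)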